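**Strategy.** Ring A is disconnected at C3–C4: C4, the α-carbon of the C18 carboxyl, becomes an ester enolate and C3 a primary bromide on the three-carbon arm at C10 of a finished ring B. One 6-exo-tet alkylation closes ring A and creates the quaternary C4; allylic strain between the ketene acetal and H-5 sends the C19 methyl axial, syn to C20, and the carboxyl equatorial. The precursor is a monocyclic methylenecyclohexane already carrying the full side chain. It comes from (+)-verbenone, whose bridgeheads fix C5 and relay C10 (cuprate addition) and C9 (kinetic protonation) before a cyclobutane fragmentation releases ring B.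

Key step: step 12

Remark: labdane numbering (C1–C20) is used for every intermediate; the target is read as (4R,5R,9S,10R)-15-acetoxylabda-8(17),13E-dien-18-oic acid, that is, carboxyl α (equatorial) and C19 methyl β (axial) at C4.

## Side-chain electrophile

Step 1
Reactants: 1 4-bromobut-1-yne
Product: 4 (E)-5-bromo-3-methylpent-2-en-1-ol, via dimethylalkenylalane 2 (not isolated), via lithium alkenylalanate 3 (not isolated)
Conditions: Me3Al, Cp2ZrCl2 (cat.), ClCH2CH2Cl, 0 °C to rt; n-BuLi, THF, −78 °C; (CH2O)n, −78 °C to rt; aq. HCl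
Reagents that add atoms: trimethylaluminium C[Al](C)C; paraformaldehyde (as formaldehyde) C=O
Why: Zirconium-catalysed Negishi carboalumination adds CH3 and Al syn across the terminal alkyne and the derived alanate is hydroxymethylated with retention, so the trisubstituted alkene should form as the E isomer (C12 trans to C15), while the primary bromide, which lies trans to the metal-bearing carbon, stays untouched.

Step 2
Reactants: 4 (E)-5-bromo-3-methylpent-2-en-1-ol
Product: 5 (E)-5-bromo-3-methylpent-2-en-1-yl pivalate
Conditions: t-BuCOCl, pyridine, DMAP (cat.), CH2Cl2, 0 °C to rt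
Reagents that add atoms: pivaloyl chloride CC(C)(C)C(Cl)=O
Why: Standard acylation of the allylic alcohol; the pivalate has no α-hydrogen and a hindered carbonyl and should therefore survive the enolate steps 5, 6 and 12.

Step 3
Reactants: 5 (E)-5-bromo-3-methylpent-2-en-1-yl pivalate
Product: 6 (E)-5-iodo-3-methylpent-2-en-1-yl pivalate
Conditions: NaI, acetone, reflux
Reagents that add atoms: sodium iodide [Na+].[I-]
Why: Finkelstein halide exchange, driven by precipitation of NaBr, gives the more reactive primary iodide needed for the hindered enolate alkylation.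

## Ring B from (+)-verbenone

Step 4
Reactants: 7 (1R,5R)-(+)-verbenone; 8 (3-bromopropoxy)(tert-butyl)dimethylsilane
Product: 10 4-[3-(tert-butyldimethylsilyloxy)propyl]-4,6,6-trimethyl-2-(trimethylsilyloxy)bicyclo[3.1.1]hept-2-ene (propyl arm anti to the C(CH3)2 bridge), via Grignard reagent 9 (not isolated)
Conditions: 8, Mg, THF, rt; then 7, CuBr·SMe2 (20 mol%), Me3SiCl, THF, −78 to −20 °C; Et3N, pentane, cold aq. NaHCO3
Reagents that add atoms: chlorotrimethylsilane C[Si](C)(C)Cl
Why: Copper-catalysed, Me3SiCl-accelerated conjugate addition of the Grignard reagent to the β,β-disubstituted enone should occur on the face opposite the C(CH3)2 bridge, which makes the quaternary C10 with the C1–C3 arm α and C20 β, and traps the enolate regiospecifically as the C8–C9 silyl enol ether.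

Step 5
Reactants: 10 silyl enol ether; 6 (E)-5-iodo-3-methylpent-2-en-1-yl pivalate
Product: 12 3-(tert-butyldimethylsilyloxy)-15-(pivaloyloxy)-4,7-cyclo-17-nor-3,4-seco-9-epi-labd-13E-en-8-one (side chain at C9 anti to the C4 bridge), via lithium enolate 11 (not isolated)
Conditions: MeLi (1.0 equiv), THF, 0 °C to rt; then 6, HMPA, −40 to 0 °C
Reagents that add atoms: none
Why: The amine-free lithium enolate released by Si–O cleavage with MeLi can only be the C8–C9 enolate because C7 is a bridgehead, and its SN2 alkylation by iodide 6 should place the side chain anti to the bridge, which is the C9 epimer of what is needed and is corrected in step 6.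

Step 6
Reactants: 12 9-epi ketone
Product: 14 3-(tert-butyldimethylsilyloxy)-15-(pivaloyloxy)-4,7-cyclo-17-nor-3,4-seco-labd-13E-en-8-one (C5/C9/C10 as in the target), via potassium enolate 13 (not isolated)
Conditions: KN(SiMe3)2, THF, 0 °C to rt; then cannulated at −78 °C into AcOH/THF; used directly
Reagents that add atoms: none
Why: Deprotonation followed by kinetic reprotonation: the only enolisable position is C9, and protonation of the potassium enolate from the open α face (anti to the bridge) should turn the side chain onto the bridge face, which sets C9 as in the target although this epimer is the less stable one in the bicycle.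

Step 7
Reactants: 14 bicyclic ketone
Product: 16 (2R,3S,4S)-3-[3-(tert-butyldimethylsilyloxy)propyl]-3-methyl-2-[(E)-3-methyl-5-(pivaloyloxy)pent-3-enyl]-4-(prop-1-en-2-yl)cyclohexan-1-one, via aluminium enolate 15 (not isolated)
Conditions: Me2AlCl (1.3 equiv), CH2Cl2, −78 to −20 °C; cold dilute aq. HCl
Reagents that add atoms: none
Why: Lewis acid-promoted cyclobutane fragmentation of a pinane-type ketone (a retro-ene-type opening): Me2AlCl on the carbonyl oxygen triggers heterolysis of the strained C7–C4 bond to the tertiary C4 cation and the C7–C8 aluminium enolate, a methyl proton is passed to oxygen and leaves as methane (isopropenyl, not isopropylidene, so C5 is kept), and because the enolate lies on the C7 side C9 is not touched.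

Step 8
Reactants: 16 isopropenyl ketone
Product: 18 3-(tert-butyldimethylsilyloxy)-15-(pivaloyloxy)-17-nor-3,4-seco-labd-13E-ene-8,18-diol (mixture at C4 and C8), via bis(9-BBN) adduct 17 (not isolated)
Conditions: 9-BBN (3 equiv), THF, 0 °C to rt; then aq. NaOAc, H2O2, 0 °C to rt
Reagents that add atoms: hydrogen peroxide OO
Why: Hydroboration–oxidation: 9-BBN adds anti-Markovnikov to the 1,1-disubstituted isopropenyl group far faster than to the trisubstituted side-chain alkene and at the same time reduces the C8 ketone, which removes the only enolisable carbonyl during the buffered peroxide work-up; the new centres C4 and C8 form as mixtures that are erased in steps 9 and 12.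

Step 9
Reactants: 18 diol
Product: 20 methyl 3-(tert-butyldimethylsilyloxy)-8-oxo-15-(pivaloyloxy)-17-nor-3,4-seco-labd-13E-en-18-oate (C4 mixture), via keto acid 19 (not isolated)
Conditions: (C5H5NH)2Cr2O7, DMF, rt; then Me3SiCHN2, MeOH–toluene, 0 °C
Reagents that add atoms: pyridinium dichromate [O-][Cr](=O)(=O)O[Cr](=O)(=O)[O-].c1cc[nH+]cc1.c1cc[nH+]cc1; (trimethylsilyl)diazomethane C[Si](C)(C)C=[N+]=[N-]
Why: Hexavalent chromium in DMF oxidises the primary alcohol to the acid and the secondary alcohol back to the ketone under non-basic conditions that leave C9 alone, and diazoalkane esterification then gives the methyl ester without base.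

Step 10
Reactants: 20 keto ester
Product: 21 methyl 3-(tert-butyldimethylsilyloxy)-15-(pivaloyloxy)-3,4-seco-labda-8(17),13E-dien-18-oate (C4 mixture)
Conditions: Zn, CH2Br2, TiCl4, THF–CH2Cl2, 0 °C to rt
Reagents that add atoms: dibromomethane BrCBr
Why: Takai–Lombardo methylenation with the titanium–zinc methylene reagent is non-basic, so the hindered enolisable C8 ketone should be converted into the exocyclic C8=C17 alkene without epimerisation at C9 and without touching the two esters.

Step 11
Reactants: 21 silyl ether
Product: 22 methyl 3-bromo-15-(pivaloyloxy)-3,4-seco-labda-8(17),13E-dien-18-oate (C4 mixture)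
Conditions: Ph3PBr2, CH2Cl2, 0 °C to rt
Reagents that add atoms: dibromotriphenylphosphorane BrP(Br)(c1ccccc1)(c1ccccc1)c1ccccc1
Why: Direct conversion of the primary silyl ether into the bromide through an alkoxyphosphonium bromide (Appel-type SN2) saves a deprotection step; the allylic pivalate, the methyl ester and the alkenes are not attacked by Ph3PBr2.

## Ring A closure and end game

Step 12
Reactants: 22 bromo ester
Product: 24 methyl (4R,5R,9S,10R)-15-(pivaloyloxy)labda-8(17),13E-dien-18-oate, via lithium ester enolate 23 (not isolated)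
Conditions: LiN(i-Pr)2 (1.2 equiv), THF, −78 °C; then DMPU, warm to 0 °C
Reagents that add atoms: none
Why: LiN(i-Pr)2 removes the C4 hydrogen of the α-branched ester (both C4 epimers of 22 give the same enolate 23), and the enolate carbon then displaces bromide at C3 in an intramolecular SN2 reaction, the familiar intramolecular ester-enolate alkylation. Ring A closes in the 6-(enolexo)-exo-tet mode through a chair-like transition state in which the C1–C3 arm, equatorial on ring B at C10, can reach only the enolate face turned towards C10. The new quaternary stereocentre C4 is controlled by allylic 1,3-strain: whichever enolate geometry forms, one oxygen of the ketene acetal is cis to C5, so H-5 must eclipse the C4=C18 bond, and the other rotamer would drive that oxygen into C6 and the axial C20 methyl. In the favoured rotamer the C19 methyl takes the axial site syn to C20 and the ester carbon C18 the equatorial site, which is the (4R) configuration of the target; a linear nitrile anion would lack this control element, which is why the ester is used. The step needs C-alkylation to outrun E2 loss of HBr and intermolecular ester condensation, and the six-membered closure next to the quaternary C10 together with the absence of any other acidic site (C8 is already the methylene, C15 is a pivalate) should secure this.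

Step 13
Reactants: 24 diester
Product: 25 (4R,5R,9S,10R)-15-hydroxylabda-8(17),13E-dien-18-oic acid
Conditions: KOH, DMSO–H2O, 110 °C; then aq. HCl
Reagents that add atoms: potassium hydroxide [K+].[OH-]
Why: Saponification with hot hydroxide cleaves the hindered equatorial tertiary methyl ester and the pivalate in one operation; both alkenes are stable to base and no stereocentre is enolisable.

Step 14
Reactants: 25 hydroxy acid
Product: 26 (4R,5R,9S,10R)-15-acetoxylabda-8(17),13E-dien-18-oic acid (CNP0190226.3)
Conditions: Ac2O, pyridine, DMAP (cat.), CH2Cl2, 0 °C to rt; aqueous work-up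
Reagents that add atoms: acetic anhydride CC(=O)OC(C)=O
Why: Acetylation of the primary allylic alcohol with Ac2O and pyridine; any mixed anhydride formed at the hindered C18 acid is hydrolysed back during the aqueous work-up.

## Compound list

1 | 4-bromobut-1-yne | C#CCCBr | starting material
2 | (E)-(4-bromo-2-methylbut-1-en-1-yl)dimethylaluminium | C[Al](C)/C=C(\C)CCBr | intermediate
3 | lithium (E)-(4-bromo-2-methylbut-1-en-1-yl)(butyl)dimethylaluminate | [Li+].CCCC[Al-](C)(C)/C=C(\C)CCBr | intermediate
4 | (E)-5-bromo-3-methylpent-2-en-1-ol | OC/C=C(\C)CCBr | intermediate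
5 | (E)-5-bromo-3-methylpent-2-en-1-yl pivalate | CC(C)(C)C(=O)OC/C=C(\C)CCBr | intermediate
6 | (E)-5-iodo-3-methylpent-2-en-1-yl pivalate | CC(C)(C)C(=O)OC/C=C(\C)CCI | intermediate
7 | (1R,5R)-(+)-verbenone, (1R,5R)-4,6,6-trimethylbicyclo[3.1.1]hept-3-en-2-one | O=C1[C@@H]2C[C@@H](C2(C)C)C(C)=C1 | starting material
8 | (3-bromopropoxy)(tert-butyl)dimethylsilane | CC(C)(C)[Si](C)(C)OCCCBr | starting material
9 | [3-(tert-butyldimethylsilyloxy)propyl]magnesium bromide | CC(C)(C)[Si](C)(C)OCCC[Mg]Br | intermediate
10 | 4-[3-(tert-butyldimethylsilyloxy)propyl]-4,6,6-trimethyl-2-(trimethylsilyloxy)bicyclo[3.1.1]hept-2-ene; bridgeheads as in 7, propyl arm anti to the C(CH3)2 bridge (C10 with C1 α, C20 β) | C[Si](C)(C)OC=1[C@@H]2C[C@@H](C2(C)C)[C@](C)(CCCO[Si](C)(C)C(C)(C)C)C1 | intermediate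
11 | lithium C8–C9 enolate corresponding to 10 | [Li]OC=1[C@@H]2C[C@@H](C2(C)C)[C@](C)(CCCO[Si](C)(C)C(C)(C)C)C1 | intermediate
12 | 3-(tert-butyldimethylsilyloxy)-15-(pivaloyloxy)-4,7-cyclo-17-nor-3,4-seco-9-epi-labd-13E-en-8-one; side chain at C9 anti to the C4 bridge | O=C1[C@@H]2C[C@@H](C2(C)C)[C@](C)(CCCO[Si](C)(C)C(C)(C)C)[C@@H]1CC/C(C)=C/COC(=O)C(C)(C)C | intermediate
13 | potassium C8–C9 enolate of 12 | [K]OC=1[C@@H]2C[C@@H](C2(C)C)[C@](C)(CCCO[Si](C)(C)C(C)(C)C)C1CC/C(C)=C/COC(=O)C(C)(C)C | intermediate
14 | 3-(tert-butyldimethylsilyloxy)-15-(pivaloyloxy)-4,7-cyclo-17-nor-3,4-seco-labd-13E-en-8-one; C5, C9, C10 as in the target, side chain syn to the C4 bridge | O=C1[C@@H]2C[C@@H](C2(C)C)[C@](C)(CCCO[Si](C)(C)C(C)(C)C)[C@H]1CC/C(C)=C/COC(=O)C(C)(C)C | intermediate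
15 | chloro(methyl)aluminium C7–C8 enolate of 16 | C[Al](Cl)OC1=CC[C@@H](C(C)=C)[C@](C)(CCCO[Si](C)(C)C(C)(C)C)[C@H]1CC/C(C)=C/COC(=O)C(C)(C)C | intermediate
16 | (2R,3S,4S)-3-[3-(tert-butyldimethylsilyloxy)propyl]-3-methyl-2-[(E)-3-methyl-5-(pivaloyloxy)pent-3-enyl]-4-(prop-1-en-2-yl)cyclohexan-1-one (17-nor-3,4-seco-labda-4(18),13E-dien-8-one skeleton) | O=C1CC[C@@H](C(C)=C)[C@](C)(CCCO[Si](C)(C)C(C)(C)C)[C@H]1CC/C(C)=C/COC(=O)C(C)(C)C | intermediate
17 | bis(9-BBN) adduct of 16: C8 O-borinate and C18 B-alkylborane (C4, C8 mixtures; ring centres as in 16) | C1(OB2C3CCCC2CCC3)CC[C@@H](C(C)CB2C3CCCC2CCC3)[C@](C)(CCCO[Si](C)(C)C(C)(C)C)[C@H]1CC/C(C)=C/COC(=O)C(C)(C)C | intermediate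
18 | 3-(tert-butyldimethylsilyloxy)-15-(pivaloyloxy)-17-nor-3,4-seco-labd-13E-ene-8,18-diol (C4, C8 mixtures; C5, C9, C10 as in the target) | OC1CC[C@@H](C(C)CO)[C@](C)(CCCO[Si](C)(C)C(C)(C)C)[C@H]1CC/C(C)=C/COC(=O)C(C)(C)C | intermediate
19 | 3-(tert-butyldimethylsilyloxy)-8-oxo-15-(pivaloyloxy)-17-nor-3,4-seco-labd-13E-en-18-oic acid (C4 mixture) | O=C1CC[C@@H](C(C)C(=O)O)[C@](C)(CCCO[Si](C)(C)C(C)(C)C)[C@H]1CC/C(C)=C/COC(=O)C(C)(C)C | intermediate
20 | methyl 3-(tert-butyldimethylsilyloxy)-8-oxo-15-(pivaloyloxy)-17-nor-3,4-seco-labd-13E-en-18-oate (C4 mixture) | O=C1CC[C@@H](C(C)C(=O)OC)[C@](C)(CCCO[Si](C)(C)C(C)(C)C)[C@H]1CC/C(C)=C/COC(=O)C(C)(C)C | intermediate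
21 | methyl 3-(tert-butyldimethylsilyloxy)-15-(pivaloyloxy)-3,4-seco-labda-8(17),13E-dien-18-oate (C4 mixture) | C=C1CC[C@@H](C(C)C(=O)OC)[C@](C)(CCCO[Si](C)(C)C(C)(C)C)[C@H]1CC/C(C)=C/COC(=O)C(C)(C)C | intermediate
22 | methyl 3-bromo-15-(pivaloyloxy)-3,4-seco-labda-8(17),13E-dien-18-oate (C4 mixture) | C=C1CC[C@@H](C(C)C(=O)OC)[C@](C)(CCCBr)[C@H]1CC/C(C)=C/COC(=O)C(C)(C)C | intermediate
23 | lithium ester enolate of 22 (C4=C18 ketene acetal) | C=C1CC[C@@H](C(C)=C(OC)O[Li])[C@](C)(CCCBr)[C@H]1CC/C(C)=C/COC(=O)C(C)(C)C | intermediate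
24 | methyl (4R,5R,9S,10R)-15-(pivaloyloxy)labda-8(17),13E-dien-18-oate | C=C1CC[C@@H]2[C@](C)(CCC[C@@]2(C)C(=O)OC)[C@H]1CC/C(C)=C/COC(=O)C(C)(C)C | intermediate
25 | (4R,5R,9S,10R)-15-hydroxylabda-8(17),13E-dien-18-oic acid | C=C1CC[C@@H]2[C@](C)(CCC[C@@]2(C)C(=O)O)[C@H]1CC/C(C)=C/CO | intermediate
26 | (4R,5R,9S,10R)-15-acetoxylabda-8(17),13E-dien-18-oic acid | C=C1CC[C@@H]2[C@](C)(CCC[C@@]2(C)C(=O)O)[C@H]1CC/C(C)=C/COC(C)=O | target

## Step count and risks

Total step count: 14. Longest linear sequence: 13 steps (steps 1–3 and 5–14, from 1); the sequence from 7 is 11 steps.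

Steps most likely to fail:

1. Step 5. The SN2 reaction at a neopentyl-like enolate carbon with an unactivated primary iodide may be so slow that base-induced loss of HI from 6 and O-alkylation take over. Fallback, azaenolate instead of enolate alkylation: setting out from 10, the silyl enol ether would be cleaved (K2CO3, MeOH, 0 °C) to the C9-unsubstituted bicyclic ketone F1. Condensation with 1,1-dimethylhydrazine (TsOH cat., EtOH, reflux) would give the N,N-dimethylhydrazone F2. Deprotonation with LiN(i-Pr)2 (THF, 0 °C) and alkylation of the more nucleophilic azaenolate with 6 would give the C9-alkylated hydrazone F3, side chain again anti to the bridge. Hydrolysis (aq. oxalic acid, Et2O) would come back to the route at 12, after which step 6 follows as before.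

2. Step 7. The tertiary C4 cation may be captured by chloride or lose the ring proton at C5 (isopropylidene formation and loss of the C5 stereocentre), or the strained ketone may enolise towards C9 before the ring opens. Fallback, halide capture and a separate elimination with the ketone masked: setting out from 14, Me3SiI (CH2Cl2, −78 °C, in the presence of (Me3Si)2NH) would open the cyclobutane to the silyl enol ether tertiary iodide F4. E2 elimination with DBU (toluene, rt) at the methyl hydrogens would give the isopropenyl silyl enol ether F5, in which C9 cannot enolise. Brief desilylation of the enol ether (K2CO3, MeOH, 0 °C) would come back to the route at 16.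

3. Step 12. Enolisation of the hindered α-branched ester may be incomplete, so that E2 loss of HBr or attack of the amide base on an ester becomes the faster process. Fallback, the same C3–C4 closure at the aldehyde oxidation level, where the α-hydrogen is far more acidic: setting out from 22, i-Bu2AlH (1.1 equiv, CH2Cl2, −78 °C) would reduce the methyl ester to the bromo aldehyde F6. KOC(CH3)3 (THF–t-BuOH, 0 °C) would form the aldehyde enolate and close ring A to the cyclised aldehyde F7, any C4 epimer being removed at this stage. Pinnick oxidation (NaClO2, NaH2PO4, 2-methylbut-2-ene, t-BuOH–H2O) would give the acid pivalate F8. Removal of the pivalate (KOH, MeOH–H2O, rt) would come back to the route at 25.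

Further compounds
F1 | step 5 | 4-[3-(tert-butyldimethylsilyloxy)propyl]-4,6,6-trimethylbicyclo[3.1.1]heptan-2-one (propyl arm anti to the bridge) | O=C1[C@@H]2C[C@@H](C2(C)C)[C@](C)(CCCO[Si](C)(C)C(C)(C)C)C1
F2 | step 5 | N,N-dimethylhydrazone of F1 | CN(C)N=C1[C@@H]2C[C@@H](C2(C)C)[C@](C)(CCCO[Si](C)(C)C(C)(C)C)C1
F3 | step 5 | N,N-dimethylhydrazone of 12 | CN(C)N=C1[C@@H]2C[C@@H](C2(C)C)[C@](C)(CCCO[Si](C)(C)C(C)(C)C)[C@@H]1CC/C(C)=C/COC(=O)C(C)(C)C
F4 | step 7 | C7–C8 trimethylsilyl enol ether of the ring-opened ketone with a 2-iodopropan-2-yl group at C5 | C[Si](C)(C)OC1=CC[C@@H](C(C)(C)I)[C@](C)(CCCO[Si](C)(C)C(C)(C)C)[C@H]1CC/C(C)=C/COC(=O)C(C)(C)C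
F5 | step 7 | C7–C8 trimethylsilyl enol ether of 16 | C[Si](C)(C)OC1=CC[C@@H](C(C)=C)[C@](C)(CCCO[Si](C)(C)C(C)(C)C)[C@H]1CC/C(C)=C/COC(=O)C(C)(C)C
F6 | step 12 | 3-bromo-15-(pivaloyloxy)-3,4-seco-labda-8(17),13E-dien-18-al (C4 mixture) | C=C1CC[C@@H](C(C)C=O)[C@](C)(CCCBr)[C@H]1CC/C(C)=C/COC(=O)C(C)(C)C
F7 | step 12 | (4R,5R,9S,10R)-15-(pivaloyloxy)labda-8(17),13E-dien-18-al | C=C1CC[C@@H]2[C@](C)(CCC[C@@]2(C)C=O)[C@H]1CC/C(C)=C/COC(=O)C(C)(C)C
F8 | step 12 | (4R,5R,9S,10R)-15-(pivaloyloxy)labda-8(17),13E-dien-18-oic acid | C=C1CC[C@@H]2[C@](C)(CCC[C@@]2(C)C(=O)O)[C@H]1CC/C(C)=C/COC(=O)C(C)(C)C
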